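## Analysis of the target

The target 26 is a bridgehead-acylated polyprenylated acylphloroglucinol built on a bicyclo[3.3.1]nonane-2,4,9-trione. Ring A (C1–C2–C3–C4–C5–C9) holds an enolised β-diketone at C2/C4 whose central carbon C3 carries a 3-hydroxy-3-methylbutyl chain. Ring B (C1–C8–C7–C6–C5–C9) is a cyclohexanone with C9 as the ketone, a gem-dimethyl group at C8 and a prenyl group at C7. Both bridgeheads are quaternary: C1 carries the (R)-2-methylbutanoyl group and C5 a prenyl group.

There are four stereocentres. C1 (S) and C5 (S) are tied to each other by the bridge. C7 (R) holds its prenyl group on the face of ring B away from ring A, cis to the C5 prenyl group. The side-chain centre (R) is independent of the core.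

Sensitive points are the two trisubstituted alkenes, the tertiary alcohol (it can close onto the enol under acid), the non-enolisable 1,3-dicarbonyl arrays at C1 and C5 (retro-Claisen cleavage by nucleophiles) and the epimerisable α-carbon of the acyl group. The synthesis is hard because C1 is congested by C8, both bridgeheads are quaternary, and four different carbon groups must be placed regiospecifically on an almost symmetric trione.

The strategy rests on C3. It lies between the C2 and C4 carbonyl groups and carries the chain, so taking it out together with the chain leaves a vicinal diketone that bridges C1 and C5.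

## Retrosynthetic reasoning

**26 ⇒ 25 ⇒ 24 (O–Si and O–CH3).** The tertiary alcohol and the enol are unmasked last. The silyl ether keeps the alcohol out of the base chemistry, and the methyl enol ether fixes the diketone as a vinylogous ester so that a bridgehead anion can be made.

**24 ⇒ 21 + 23 (C1–acyl bond).** In 21 the C1–H bond is flanked by the C2 and C9 carbonyl groups and is the only acidic C–H left, because C3 already carries its chain. Cutting here brings in the acyl group, with its labile α-centre, as late as possible. Acid chloride 23 comes from acid 22.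

**21 ⇒ 20 (O–CH3).** O-Methylation of enol 20. The regioisomer with the carbonyl group next to C1–H is the one required.

**20 ⇒ 13 + 19 (C2–C3 and C3–C4).** Both bonds to C3 are cut, which removes one ring carbon together with the side chain. This leaves the bridged 1,2-diketone 13 and the diazoalkane 19. The forward step has to add 19 to the diketone, shift the acyl carbon, and leave the bridging ketone alone. What is gained is that ring A, its oxidation pattern and the C3 substituent arrive in one operation, so no later C3 alkylation is needed.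

**19 ⇒ 18 ⇒ 17 ⇒ 16 ⇒ 15 ⇒ 14.** The diazoalkane is traced through hydrazone 18 to aldehyde 17. The aldehyde comes from lactone 14 by reduction to diol 15, double silylation to 16 and selective oxidation of the primary silyl ether.

**13 ⇒ 12 (C1–C(=O) bond of the two-carbon bridge).** Keto ester 12 has only one enolisable position, the CH2 group that becomes C1. The forward step must acylate that carbon with the axial oxalyl ester and must not let a nucleophile reopen the strained trione.

**12 ⇒ 10 + 11, and 10 ⇒ 9 (C5–C(=O) bond).** The oxalyl carbon is attached second, after the prenyl group. An electrophile enters the enol ether 10 axially, anti to the ring prenyl group, so this order places the future bridge trans and the C5 prenyl group cis to the C7 prenyl group, as the target requires. The opposite order would give the C7 epimeric series.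

**9 ⇒ 7 + 8.** Kinetic prenylation of ketone 7 at the α-carbon remote from the quaternary centre.

**7 ⇒ 6 ⇒ 5 ⇒ 4.** The gem-dimethyl carbon is cut into two methyl conjugate additions with an enone regeneration between them.

**4 ⇒ 3 ⇒ 1 + 2.** Robinson-type disconnection into enone 1 and aldehyde 2. The α-carbon of 2 becomes C7, so an amine catalyst can set the absolute configuration of the whole core at the first C–C bond, with the prenyl group already in place.

## Alternatives that were turned down

**Alternative 1: [4+2] assembly of ring B.** The C5–C6 and C7–C8 bonds are cut. In the forward step triisopropyl[(4-methylpenta-1,3-dien-2-yl)oxy]silane A1 and 3-(prop-2-enoyl)-1,3-oxazolidin-2-one A2 combine under [Cu(t-Bu-box)](SbF6)2 (divalent copper) to the cyclohexene imide A3, with C9 as a regiodefined silyl enol ether.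
- For it: catalytic enantiocontrol of acryloyl imide cycloadditions is highly developed. On predictability of the absolute configuration at C7 it is at least as strong as step 1 of the chosen route.
- Against it: A1 carries a cis methyl group on the reacting terminus, which disfavours the s-cis conformer and makes the bond to the future C8 slow. The imide carbon of A3 must then be turned into a prenyl group over several steps. The C5 prenyl group, all of ring A, the C3 chain and the C1 acyl group are still missing.
- Comparison: it delivers only the equivalent of ketone 7, in more steps. The chosen route reaches 7 in five steps with the prenyl group present from the start, and spends its key step on ring A, which this alternative leaves open.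

**Alternative 2: gold carbocyclisation on a desymmetrised dimedone.** The C1–C2 bond is cut. The mono(silyl enol ether) A4 of 2-prenyl-2-propargyldimedone cyclises under [Au(NCMe)(P(t-Bu)2(biphenyl-2-yl))]SbF6 (monovalent gold): the enol ether carbon attacks the alkyne terminus in a 6-endo-dig mode and gives the bicyclic enedione A5.
- For it: the bicyclic skeleton, the C8 gem-dimethyl group and the C5 quaternary centre come very quickly from dimedone. Gold-catalysed closure of bridged rings from silyl enol ethers has better precedent than the bridged Claisen closure of step 9, so on reaching the bicycle it is the stronger plan.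
- Against it: the absolute configuration depends on an enantioselective enolisation of a prochiral dione. A5 has a C6 carbonyl group that the target lacks, has no C7 prenyl group, and has an alkene where ring A needs a 2,4-dione. Removing the C6 oxygen beside the C9 ketone and the alkenes, oxidising C2 and C4, alkylating C3 and acylating C1 is a long redox sequence.
- Comparison: the chosen route forms ring A at the final oxidation level with the C3 chain attached and needs five steps after the key step.

**Alternative 3: epoxide-triggered, group-selective closure of ring B.** The C1–C8 bond is cut. Trimethylsilyl triflate opens the epoxide of the dimethoxycyclohexadiene A6 at its tertiary carbon, one of the two diastereotopic enol ethers attacks through C1, and the bicyclic ketone A7 results.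
- For it: the stereochemistry follows from one epoxide centre through a chair-like transition state. A7 already has the methoxy group at C4 and, after oxidation of C2, gives exactly the vinylogous ester needed for bridgehead acylation. On that point it is stronger than step 16 of the chosen route, which cannot control which enol oxygen is methylated.
- Against it: C7 carries a hydroxyl group where the target needs a prenyl group. Replacing a hindered secondary carbinol next to C8 by carbon with defined configuration is long and uncertain. C2 must still be oxidised, and the saturated, oxygenated C3 chain must be attached by vinylic metalation with a non-allylic electrophile, which is a poor reaction.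
- Comparison: the chosen route carries the C7 prenyl group from the first step and brings C3 in with its chain.

Key step: step 15

## Remarks on the chemistry

- Compounds 20, 25 and 26 are written as the C4 enol; the C2 enol is a tautomer of the same compound.
- Ketone 9 is carried as a mixture of epimers at the newly alkylated carbon, which becomes trigonal in step 7.
- Aldehyde 2 and acid 22 are taken as purchasable.

## Steps

Step 1
Reactants: 1 methyl vinyl ketone; 2 5-methylhex-4-enal
Product: 3 (2S)-2-(3-methylbut-2-en-1-yl)-5-oxohexanal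
Conditions: (S)-2-(methoxydiphenylmethyl)pyrrolidine (5 mol%), ethyl 3,4-dihydroxybenzoate (20 mol%), neat, 4 °C
Reagents that add atoms: none
Why: Enamine-mediated Michael addition of the aldehyde to the enone; the E-enamine should be attacked on the face away from the diphenyl(methoxy)methyl group, which gives the (S) centre that becomes C7, while the catechol activates 1 by hydrogen bonding.

Step 2
Reactants: 3 (2S)-2-(3-methylbut-2-en-1-yl)-5-oxohexanal
Product: 4 (4S)-4-(3-methylbut-2-en-1-yl)cyclohex-2-en-1-one
Conditions: LiOH, i-PrOH, rt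
Reagents that add atoms: none
Why: Intramolecular aldol condensation (second stage of a Robinson annulation); the methyl ketone enolate adds to the aldehyde and E1cB loss of water gives the enone, after which the stereocentre is the γ-carbon and no longer α to a carbonyl group.

Step 3
Reactants: 4 (4S)-4-(3-methylbut-2-en-1-yl)cyclohex-2-en-1-one
Product: 5 trimethyl{[(3S,4S)-3-methyl-4-(3-methylbut-2-en-1-yl)cyclohex-1-en-1-yl]oxy}silane (methyl trans to prenyl)
Conditions: Me2CuLi, TMSCl, THF, −78 °C; Et3N, pentane, aq. NaHCO3
Reagents that add atoms: lithium dimethylcuprate, [Li+].C[Cu-]C; chlorotrimethylsilane, C[Si](C)(C)Cl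
Why: Conjugate addition of a methyl cuprate, accelerated and trapped by TMSCl; the methyl group should add anti to the C4 prenyl group (this centre is removed in step 4) and the enolate is fixed as a regiodefined silyl enol ether.

Step 4
Reactants: 5 trimethyl{[(3S,4S)-3-methyl-4-(3-methylbut-2-en-1-yl)cyclohex-1-en-1-yl]oxy}silane
Product: 6 (4S)-3-methyl-4-(3-methylbut-2-en-1-yl)cyclohex-2-en-1-one
Conditions: Pd(OAc)2 (1.05 equiv), MeCN, rt
Reagents that add atoms: none
Why: Saegusa–Ito oxidation; the palladium enolate undergoes β-hydride elimination toward C3 and restores the enone with the new methyl group on the β-carbon, while C4 is not touched.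

Step 5
Reactants: 6 (4S)-3-methyl-4-(3-methylbut-2-en-1-yl)cyclohex-2-en-1-one
Product: 7 (4S)-3,3-dimethyl-4-(3-methylbut-2-en-1-yl)cyclohexan-1-one
Conditions: Me2CuLi, Et2O, 0 °C; aq. NH4Cl
Reagents that add atoms: lithium dimethylcuprate, [Li+].C[Cu-]C
Why: A second cuprate conjugate addition to the β,β-disubstituted enone builds the quaternary gem-dimethyl carbon (C8 of the target); no new stereocentre is formed.

Step 6
Reactants: 7 (4S)-3,3-dimethyl-4-(3-methylbut-2-en-1-yl)cyclohexan-1-one; 8 1-bromo-3-methylbut-2-ene (prenyl bromide)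
Product: 9 (4R)-5,5-dimethyl-2,4-bis(3-methylbut-2-en-1-yl)cyclohexan-1-one (C2 epimers)
Conditions: LDA, THF, −78 °C; then 8, DMPU, −78 → −20 °C
Reagents that add atoms: none
Why: Kinetic enolate alkylation; lithium diisopropylamide removes a proton from the CH2 group remote from the quaternary carbon (the other α-CH2 is neopentylic) and the enolate is alkylated by the allylic bromide; the configuration of the new centre does not matter because it becomes trigonal in step 7.

Step 7
Reactants: 9 (4R)-5,5-dimethyl-2,4-bis(3-methylbut-2-en-1-yl)cyclohexan-1-one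
Product: 10 trimethyl{[(4R)-5,5-dimethyl-2,4-bis(3-methylbut-2-en-1-yl)cyclohex-1-en-1-yl]oxy}silane
Conditions: TMSCl, NaI, Et3N, MeCN, rt → 40 °C
Reagents that add atoms: chlorotrimethylsilane, C[Si](C)(C)Cl
Why: Silylation under equilibrating conditions (iodotrimethylsilane formed in situ, amine base) should favour the tetrasubstituted enol ether over the isomer toward the neopentylic CH2 group.

Step 8
Reactants: 10 trimethyl{[(4R)-5,5-dimethyl-2,4-bis(3-methylbut-2-en-1-yl)cyclohex-1-en-1-yl]oxy}silane; 11 methyl chlorooxoacetate
Product: 12 methyl 2-[(1R,5R)-4,4-dimethyl-1,5-bis(3-methylbut-2-en-1-yl)-2-oxocyclohexyl]-2-oxoacetate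
Conditions: 11, ZnCl2 (10 mol%), CH2Cl2, −20 °C → rt
Reagents that add atoms: none
Why: Lewis-acid-promoted C-acylation of a silyl enol ether by an acid chloride (Mukaiyama-type acylation); the electrophile should approach axially on the face anti to the ring prenyl group, the other face being screened by the axial methyl group across the ring, so the oxalyl group ends trans and the new quaternary prenyl group cis to the existing prenyl group (this sets C5 of the target relative to C7).

Step 9
Reactants: 12 methyl 2-[(1R,5R)-4,4-dimethyl-1,5-bis(3-methylbut-2-en-1-yl)-2-oxocyclohexyl]-2-oxoacetate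
Product: 13 (1S,3R,5R)-2,2-dimethyl-3,5-bis(3-methylbut-2-en-1-yl)bicyclo[3.2.1]octane-6,7,8-trione
Conditions: LiN(SiMe3)2, THF (0.01 M), −78 °C; cannulated into AcOH/THF, −78 °C
Reagents that add atoms: none
Why: Proposed new method: the ring ketone of 12 has one enolisable position (the CH2 group next to the gem-dimethyl carbon), and its lithium enolate can reach the ester carbonyl of the axial oxalyl group through a five-membered transition state [5-(enolendo)-exo-trig]; the tetrahedral adduct of an oxalate-type ester should persist at −78 °C, as in the mono-addition of organometallic reagents to dialkyl oxalates, so that methoxide is set free only in the acidic quench and cannot reopen the strained, non-enolisable trione by retro-Claisen cleavage; the closest known reaction is the Claisen closure of α-oxalyl ketones to cyclopentane-1,2,4-triones, which has not been shown for a bridged product that cannot enolise; the new bridgehead centre is fixed by the cis bridge.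

Step 10
Reactants: 14 5,5-dimethyldihydrofuran-2(3H)-one
Product: 15 4-methylpentane-1,4-diol
Conditions: LiAlH4, THF, 0 °C → rt; H2O, aq. NaOH
Reagents that add atoms: none
Why: Hydride reduction of the lactone to the 1,4-diol.

Step 11
Reactants: 15 4-methylpentane-1,4-diol
Product: 16 2-methyl-2,5-bis[(triethylsilyl)oxy]pentane
Conditions: TESOTf, 2,6-lutidine, CH2Cl2, −78 → 0 °C
Reagents that add atoms: triethylsilyl trifluoromethanesulfonate, CC[Si](CC)(CC)OS(=O)(=O)C(F)(F)F
Why: Silylation of both hydroxyl groups; the silyl triflate is needed for the tertiary alcohol.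

Step 12
Reactants: 16 2-methyl-2,5-bis[(triethylsilyl)oxy]pentane
Product: 17 4-methyl-4-[(triethylsilyl)oxy]pentanal
Conditions: (COCl)2, DMSO, CH2Cl2, −78 → −30 °C; Et3N, −78 °C → rt
Reagents that add atoms: none
Why: Under Swern conditions a primary triethylsilyl ether is cleaved by the chlorosulfonium salt and oxidised directly to the aldehyde, while the hindered tertiary silyl ether is inert.

Step 13
Reactants: 17 4-methyl-4-[(triethylsilyl)oxy]pentanal
Product: 18 {4-methyl-4-[(triethylsilyl)oxy]pentylidene}hydrazine
Conditions: N2H4·H2O (10 equiv), EtOH, 0 °C → rt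
Reagents that add atoms: hydrazine (as hydrate), NN
Why: Condensation to the N-unsubstituted hydrazone; the large excess of hydrazine suppresses azine formation.

Step 14
Reactants: 18 {4-methyl-4-[(triethylsilyl)oxy]pentylidene}hydrazine
Product: 19 triethyl[(5-diazo-2-methylpentan-2-yl)oxy]silane (cold solution, used at once)
Conditions: (COCl)2, DMSO, THF, −78 °C; then 18, Et3N, −78 °C; cold filtration
Reagents that add atoms: none
Why: Swern-type dehydrogenation of a hydrazone; S-amination by the chlorosulfonium salt and base-induced loss of dimethyl sulfide give the diazoalkane at −78 °C, where a non-stabilised diazoalkane should survive.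

Step 15
Reactants: 13 (1S,3R,5R)-2,2-dimethyl-3,5-bis(3-methylbut-2-en-1-yl)bicyclo[3.2.1]octane-6,7,8-trione; 19 triethyl[(5-diazo-2-methylpentan-2-yl)oxy]silane
Product: 20 (1R,5S,7R)-4-hydroxy-8,8-dimethyl-5,7-bis(3-methylbut-2-en-1-yl)-3-{3-methyl-3-[(triethylsilyl)oxy]butyl}bicyclo[3.3.1]non-3-ene-2,9-dione
Conditions: Sc(OTf)3 (10 mol%), toluene/CH2Cl2, −78 → −40 °C; slow addition of 19 (1.2 equiv)
Reagents that add atoms: none
Why: The 1,2-diketone of 13 chelates Sc(OTf)3 and the nucleophilic carbon of 19 adds to one of its carbonyl groups to give a diazonium alkoxide. The neighbouring acyl carbon then migrates to the diazonium carbon as N2 leaves, which places the new carbon between the two former diketone carbons and forms the C2–C3 and C3–C4 bonds; the 2-substituted 1,3-diketone tautomerises to enol 20. The closest known reactions are the Büchner–Curtius–Schlotterbeck homologation of cyclic 1,2-diketones with diazoalkanes to 2-substituted 1,3-diketones and the Sc(OTf)3-catalysed ring expansion of cycloalkanones with non-stabilised diazoalkanes. Ring A is not closed by a cyclisation; it arises by one-carbon expansion of the five-membered diketone ring to a six-membered ring, with relief of the strain of the bicyclo[3.2.1]octanetrione. No new stereocentre is formed, because C3 becomes trigonal on enolisation and the three existing centres take no part. The step needs chemoselectivity for the vicinal diketone over the bridging ketone, which the bidentate binding of the Lewis acid and the higher electrophilicity of the strained, dipole-opposed dione should provide. It also needs acyl migration rather than migration of a bridgehead carbon or epoxide closure; the bridgehead carbons are α to the bridging ketone and are therefore poor migrating groups, and addition at either diketone carbonyl leads to the same product after the acyl shift. Low temperature, slow addition and only a small excess of 19 should limit O-alkylation of the acidic product by the diazoalkane.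

Step 16
Reactants: 20 (1R,5S,7R)-4-hydroxy-8,8-dimethyl-5,7-bis(3-methylbut-2-en-1-yl)-3-{3-methyl-3-[(triethylsilyl)oxy]butyl}bicyclo[3.3.1]non-3-ene-2,9-dione
Product: 21 (1R,5S,7R)-4-methoxy-8,8-dimethyl-5,7-bis(3-methylbut-2-en-1-yl)-3-{3-methyl-3-[(triethylsilyl)oxy]butyl}bicyclo[3.3.1]non-3-ene-2,9-dione
Conditions: TMSCHN2, MeOH/toluene (1:4), 0 °C → rt
Reagents that add atoms: trimethylsilyldiazomethane, C[Si](C)(C)C=[N+]=[N-]
Why: O-Methylation of the enol by diazomethane released in situ; methylation at the other enol oxygen is expected to compete, so 21 (carbonyl group at C2, next to the C1–H bond) is separated by chromatography and material methylated at the other oxygen is hydrolysed back to 20 with aqueous LiOH and resubmitted.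

Step 17
Reactants: 22 (2R)-2-methylbutanoic acid
Product: 23 (2R)-2-methylbutanoyl chloride
Conditions: (COCl)2, DMF (cat.), CH2Cl2, 0 °C → rt
Reagents that add atoms: oxalyl chloride, O=C(Cl)C(=O)Cl
Why: Acid chloride formation through the chloroiminium (Vilsmeier-type) species; without added amine base no ketene forms, so the α-stereocentre should be retained.

Step 18
Reactants: 21 (1R,5S,7R)-4-methoxy-8,8-dimethyl-5,7-bis(3-methylbut-2-en-1-yl)-3-{3-methyl-3-[(triethylsilyl)oxy]butyl}bicyclo[3.3.1]non-3-ene-2,9-dione; 23 (2R)-2-methylbutanoyl chloride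
Product: 24 (1S,5S,7R)-4-methoxy-8,8-dimethyl-1-[(2R)-2-methylbutanoyl]-5,7-bis(3-methylbut-2-en-1-yl)-3-{3-methyl-3-[(triethylsilyl)oxy]butyl}bicyclo[3.3.1]non-3-ene-2,9-dione
Conditions: lithium 2,2,6,6-tetramethylpiperidide, THF, −78 °C; then 23, −78 → −40 °C
Reagents that add atoms: none
Why: Bridgehead deprotonation between the C2 and C9 carbonyl groups by a hindered lithium amide and C-acylation of the bridgehead lithium species; C3 has no hydrogen, so no vinylic lithiation competes, substitution at the bridgehead can only occur with retention, and a slight deficit of base should keep 23 from forming a ketene and so protect the side-chain stereocentre.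

Step 19
Reactants: 24 (1S,5S,7R)-4-methoxy-8,8-dimethyl-1-[(2R)-2-methylbutanoyl]-5,7-bis(3-methylbut-2-en-1-yl)-3-{3-methyl-3-[(triethylsilyl)oxy]butyl}bicyclo[3.3.1]non-3-ene-2,9-dione
Product: 25 (1S,5S,7R)-4-hydroxy-8,8-dimethyl-1-[(2R)-2-methylbutanoyl]-5,7-bis(3-methylbut-2-en-1-yl)-3-{3-methyl-3-[(triethylsilyl)oxy]butyl}bicyclo[3.3.1]non-3-ene-2,9-dione
Conditions: LiCl, DMSO, 120 °C; then 0.1 M HCl, 0 °C
Reagents that add atoms: none
Why: Nucleophilic demethylation of the vinylogous ester; chloride attacks the O-methyl group (SN2) and the stabilised triketone enolate leaves, under near-neutral conditions that should spare the prenyl groups, the silyl ether and the α-centre of the acyl group.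

Step 20
Reactants: 25 (1S,5S,7R)-4-hydroxy-8,8-dimethyl-1-[(2R)-2-methylbutanoyl]-5,7-bis(3-methylbut-2-en-1-yl)-3-{3-methyl-3-[(triethylsilyl)oxy]butyl}bicyclo[3.3.1]non-3-ene-2,9-dione
Product: 26 (1S,5S,7R)-4-hydroxy-3-(3-hydroxy-3-methylbutyl)-8,8-dimethyl-1-[(2R)-2-methylbutanoyl]-5,7-bis(3-methylbut-2-en-1-yl)bicyclo[3.3.1]non-3-ene-2,9-dione (CNP0326306.1)
Conditions: HF·pyridine, pyridine, THF, 0 °C → rt
Reagents that add atoms: none
Why: Fluoride cleavage of the tertiary silyl ether; buffering with pyridine should prevent acid-catalysed closure of the tertiary alcohol onto the enol.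

## Compound list

1 | methyl vinyl ketone (but-3-en-2-one) | CC(=O)C=C | starting material
2 | 5-methylhex-4-enal | CC(C)=CCCC=O | starting material
3 | (2S)-2-(3-methylbut-2-en-1-yl)-5-oxohexanal | CC(=O)CC[C@@H](CC=C(C)C)C=O | intermediate
4 | (4S)-4-(3-methylbut-2-en-1-yl)cyclohex-2-en-1-one | O=C1CC[C@@H](CC=C(C)C)C=C1 | intermediate
5 | trimethyl{[(3S,4S)-3-methyl-4-(3-methylbut-2-en-1-yl)cyclohex-1-en-1-yl]oxy}silane | C[Si](C)(C)OC1=C[C@@H](C)[C@H](CC=C(C)C)CC1 | intermediate
6 | (4S)-3-methyl-4-(3-methylbut-2-en-1-yl)cyclohex-2-en-1-one | O=C1C=C(C)[C@H](CC=C(C)C)CC1 | intermediate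
7 | (4S)-3,3-dimethyl-4-(3-methylbut-2-en-1-yl)cyclohexan-1-one | O=C1CC(C)(C)[C@H](CC=C(C)C)CC1 | intermediate
8 | 1-bromo-3-methylbut-2-ene (prenyl bromide) | CC(C)=CCBr | starting material
9 | (4R)-5,5-dimethyl-2,4-bis(3-methylbut-2-en-1-yl)cyclohexan-1-one (C2 epimers) | O=C1C(CC=C(C)C)C[C@@H](CC=C(C)C)C(C)(C)C1 | intermediate
10 | trimethyl{[(4R)-5,5-dimethyl-2,4-bis(3-methylbut-2-en-1-yl)cyclohex-1-en-1-yl]oxy}silane | C[Si](C)(C)OC1=C(CC=C(C)C)C[C@@H](CC=C(C)C)C(C)(C)C1 | intermediate
11 | methyl chlorooxoacetate | COC(=O)C(Cl)=O | starting material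
12 | methyl 2-[(1R,5R)-4,4-dimethyl-1,5-bis(3-methylbut-2-en-1-yl)-2-oxocyclohexyl]-2-oxoacetate | COC(=O)C(=O)[C@]1(CC=C(C)C)C[C@@H](CC=C(C)C)C(C)(C)CC1=O | intermediate
13 | (1S,3R,5R)-2,2-dimethyl-3,5-bis(3-methylbut-2-en-1-yl)bicyclo[3.2.1]octane-6,7,8-trione | [C@H]12C(=O)C(=O)[C@](CC=C(C)C)(C[C@@H](CC=C(C)C)C1(C)C)C2=O | intermediate
14 | 5,5-dimethyldihydrofuran-2(3H)-one | CC1(C)CCC(=O)O1 | starting material
15 | 4-methylpentane-1,4-diol | CC(C)(O)CCCO | intermediate
16 | 2-methyl-2,5-bis[(triethylsilyl)oxy]pentane | CC[Si](CC)(CC)OCCCC(C)(C)O[Si](CC)(CC)CC | intermediate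
17 | 4-methyl-4-[(triethylsilyl)oxy]pentanal | CC[Si](CC)(CC)OC(C)(C)CCC=O | intermediate
18 | {4-methyl-4-[(triethylsilyl)oxy]pentylidene}hydrazine | CC[Si](CC)(CC)OC(C)(C)CCC=NN | intermediate
19 | triethyl[(5-diazo-2-methylpentan-2-yl)oxy]silane | CC[Si](CC)(CC)OC(C)(C)CCC=[N+]=[N-] | intermediate
20 | (1R,5S,7R)-4-hydroxy-8,8-dimethyl-5,7-bis(3-methylbut-2-en-1-yl)-3-{3-methyl-3-[(triethylsilyl)oxy]butyl}bicyclo[3.3.1]non-3-ene-2,9-dione | [C@H]12C(=O)C(CCC(C)(C)O[Si](CC)(CC)CC)=C(O)[C@](CC=C(C)C)(C[C@@H](CC=C(C)C)C1(C)C)C2=O | intermediate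
21 | (1R,5S,7R)-4-methoxy-8,8-dimethyl-5,7-bis(3-methylbut-2-en-1-yl)-3-{3-methyl-3-[(triethylsilyl)oxy]butyl}bicyclo[3.3.1]non-3-ene-2,9-dione | [C@H]12C(=O)C(CCC(C)(C)O[Si](CC)(CC)CC)=C(OC)[C@](CC=C(C)C)(C[C@@H](CC=C(C)C)C1(C)C)C2=O | intermediate
22 | (2R)-2-methylbutanoic acid | CC[C@@H](C)C(=O)O | starting material
23 | (2R)-2-methylbutanoyl chloride | CC[C@@H](C)C(=O)Cl | intermediate
24 | (1S,5S,7R)-4-methoxy-8,8-dimethyl-1-[(2R)-2-methylbutanoyl]-5,7-bis(3-methylbut-2-en-1-yl)-3-{3-methyl-3-[(triethylsilyl)oxy]butyl}bicyclo[3.3.1]non-3-ene-2,9-dione | CC[C@@H](C)C(=O)[C@]12C(=O)C(CCC(C)(C)O[Si](CC)(CC)CC)=C(OC)[C@](CC=C(C)C)(C[C@@H](CC=C(C)C)C1(C)C)C2=O | intermediate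
25 | (1S,5S,7R)-4-hydroxy-8,8-dimethyl-1-[(2R)-2-methylbutanoyl]-5,7-bis(3-methylbut-2-en-1-yl)-3-{3-methyl-3-[(triethylsilyl)oxy]butyl}bicyclo[3.3.1]non-3-ene-2,9-dione | CC[C@@H](C)C(=O)[C@]12C(=O)C(CCC(C)(C)O[Si](CC)(CC)CC)=C(O)[C@](CC=C(C)C)(C[C@@H](CC=C(C)C)C1(C)C)C2=O | intermediate
26 | (1S,5S,7R)-4-hydroxy-3-(3-hydroxy-3-methylbutyl)-8,8-dimethyl-1-[(2R)-2-methylbutanoyl]-5,7-bis(3-methylbut-2-en-1-yl)bicyclo[3.3.1]non-3-ene-2,9-dione (CNP0326306.1) | CC[C@@H](C)C(=O)[C@]12C(=O)C(CCC(C)(C)O)=C(O)[C@](CC=C(C)C)(C[C@@H](CC=C(C)C)C1(C)C)C2=O | target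

## Step count and least certain steps

Total: 20 steps. Longest linear sequence: 14 steps (steps 1–9, 15, 16, 18, 19, 20).

**Step 9 (the one step without precedent on its substrate class).** The most likely failures are O-acylation of the enolate to an enol lactone, reopening of the strained trione by released methoxide (retro-Claisen cleavage or transfer of the oxalyl group to the enolisable side), and intermolecular condensation at the keto carbonyl.
Fallback with known reactions, from 10 back to 13. A BF3·OEt2-mediated Mukaiyama aldol addition of 10 to 2,2-dimethoxyacetaldehyde, with the same facial preference as step 8, should give 2-(1-hydroxy-2,2-dimethoxyethyl)-5,5-dimethyl-2,4-bis(3-methylbut-2-en-1-yl)cyclohexan-1-one F1. Aqueous trifluoroacetic acid at 0 °C unmasks the aldehyde, and acid-catalysed intramolecular aldol addition of the ring ketone enol closes the two-carbon bridge to 6,7-dihydroxy-2,2-dimethyl-3,5-bis(3-methylbut-2-en-1-yl)bicyclo[3.2.1]octan-8-one F2. Swern oxidation of the vicinal diol then gives 13.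

**Step 15 (key step).** The most likely failures are O-alkylation of the acidic enol product by the diazoalkane, epoxide closure of the diazonium alkoxide, migration of a bridgehead carbon instead of the acyl carbon, and loss of 19 before it reacts.
Fallback from 10 to 20, which bypasses 13 and 19. Effenberger cyclisation of 10 with malonyl dichloride (then KOH, BnEt3NCl) should give 4-hydroxy-8,8-dimethyl-5,7-bis(3-methylbut-2-en-1-yl)bicyclo[3.3.1]non-3-ene-2,9-dione F3. Et3N-mediated Michael addition of its C3 to 1 gives 4-hydroxy-8,8-dimethyl-5,7-bis(3-methylbut-2-en-1-yl)-3-(3-oxobutyl)bicyclo[3.3.1]non-3-ene-2,9-dione F4. Excess MeMgBr with CeCl3 at −78 °C adds to the side-chain methyl ketone, while ring A is protected as its enolate and the bridging ketone is hindered, and gives 4-hydroxy-3-(3-hydroxy-3-methylbutyl)-8,8-dimethyl-5,7-bis(3-methylbut-2-en-1-yl)bicyclo[3.3.1]non-3-ene-2,9-dione F5. TESOTf and 2,6-lutidine, followed by K2CO3 in methanol to cleave the silyl enol ether, return to 20.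

**Step 8.** The most likely failures are acylation at the enol oxygen, protodesilylation by adventitious HCl, and insufficient facial selectivity at the new quaternary carbon.
Fallback from 10 to 12. A Mukaiyama aldol addition of 10 to methyl glyoxylate (BF3·OEt2, CH2Cl2, −78 °C) can only form the C–C bond and should give methyl 2-[4,4-dimethyl-1,5-bis(3-methylbut-2-en-1-yl)-2-oxocyclohexyl]-2-hydroxyacetate F6. Dess–Martin oxidation of the carbinol gives 12.

**Step 14.** The most likely failures are azine formation, loss of N2 from the primary diazoalkane with 1,2-hydrogen shift, and carry-over of amine salts that deactivate Sc(OTf)3 in step 15.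
Fallback from 17 to 19. Condensation of 17 with 1,2-bis(tert-butyldimethylsilyl)hydrazine (Sc(OTf)3 cat.) gives the storable 1-(tert-butyldimethylsilyl)-2-{4-methyl-4-[(triethylsilyl)oxy]pentylidene}hydrazine F7. Oxidation with (difluoroiodo)benzene and 2-chloropyridine at −78 °C then releases 19 in solution.

**Step 18.** The most likely failures are incomplete lithiation or slow acylation at the bridgehead next to the gem-dimethyl carbon, and ketene formation from 23 with loss of configurational purity.
Fallback from 21 to 24. Lithiation as before and a quench with iodine give 1-iodo-4-methoxy-8,8-dimethyl-5,7-bis(3-methylbut-2-en-1-yl)-3-{3-methyl-3-[(triethylsilyl)oxy]butyl}bicyclo[3.3.1]non-3-ene-2,9-dione F8. Iodine–magnesium exchange with i-PrMgCl·LiCl and addition to (R)-2-methylbutanal give 1-(1-hydroxy-2-methylbutyl)-4-methoxy-8,8-dimethyl-5,7-bis(3-methylbut-2-en-1-yl)-3-{3-methyl-3-[(triethylsilyl)oxy]butyl}bicyclo[3.3.1]non-3-ene-2,9-dione F9. Dess–Martin oxidation gives 24.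

## Further compounds

F1 | step 9 | 2-(1-hydroxy-2,2-dimethoxyethyl)-5,5-dimethyl-2,4-bis(3-methylbut-2-en-1-yl)cyclohexan-1-one (ring centres as in 12, carbinol epimers) | COC(OC)C(O)[C@]1(CC=C(C)C)C[C@@H](CC=C(C)C)C(C)(C)CC1=O
F2 | step 9 | 6,7-dihydroxy-2,2-dimethyl-3,5-bis(3-methylbut-2-en-1-yl)bicyclo[3.2.1]octan-8-one (ring centres as in 13, carbinol epimers) | [C@H]12C(O)C(O)[C@](CC=C(C)C)(C[C@@H](CC=C(C)C)C1(C)C)C2=O
F3 | step 15 | 4-hydroxy-8,8-dimethyl-5,7-bis(3-methylbut-2-en-1-yl)bicyclo[3.3.1]non-3-ene-2,9-dione | [C@H]12C(=O)C=C(O)[C@](CC=C(C)C)(C[C@@H](CC=C(C)C)C1(C)C)C2=O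
F4 | step 15 | 4-hydroxy-8,8-dimethyl-5,7-bis(3-methylbut-2-en-1-yl)-3-(3-oxobutyl)bicyclo[3.3.1]non-3-ene-2,9-dione | [C@H]12C(=O)C(CCC(C)=O)=C(O)[C@](CC=C(C)C)(C[C@@H](CC=C(C)C)C1(C)C)C2=O
F5 | step 15 | 4-hydroxy-3-(3-hydroxy-3-methylbutyl)-8,8-dimethyl-5,7-bis(3-methylbut-2-en-1-yl)bicyclo[3.3.1]non-3-ene-2,9-dione | [C@H]12C(=O)C(CCC(C)(C)O)=C(O)[C@](CC=C(C)C)(C[C@@H](CC=C(C)C)C1(C)C)C2=O
F6 | step 8 | methyl 2-[4,4-dimethyl-1,5-bis(3-methylbut-2-en-1-yl)-2-oxocyclohexyl]-2-hydroxyacetate (ring centres as in 12, carbinol epimers) | COC(=O)C(O)[C@]1(CC=C(C)C)C[C@@H](CC=C(C)C)C(C)(C)CC1=O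
F7 | step 14 | 1-(tert-butyldimethylsilyl)-2-{4-methyl-4-[(triethylsilyl)oxy]pentylidene}hydrazine | CC[Si](CC)(CC)OC(C)(C)CCC=NN[Si](C)(C)C(C)(C)C
F8 | step 18 | 1-iodo-4-methoxy-8,8-dimethyl-5,7-bis(3-methylbut-2-en-1-yl)-3-{3-methyl-3-[(triethylsilyl)oxy]butyl}bicyclo[3.3.1]non-3-ene-2,9-dione | I[C@]12C(=O)C(CCC(C)(C)O[Si](CC)(CC)CC)=C(OC)[C@](CC=C(C)C)(C[C@@H](CC=C(C)C)C1(C)C)C2=O
F9 | step 18 | 1-(1-hydroxy-2-methylbutyl)-4-methoxy-8,8-dimethyl-5,7-bis(3-methylbut-2-en-1-yl)-3-{3-methyl-3-[(triethylsilyl)oxy]butyl}bicyclo[3.3.1]non-3-ene-2,9-dione (carbinol epimers) | CC[C@@H](C)C(O)[C@]12C(=O)C(CCC(C)(C)O[Si](CC)(CC)CC)=C(OC)[C@](CC=C(C)C)(C[C@@H](CC=C(C)C)C1(C)C)C2=O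
A1 | alternative 1 | triisopropyl[(4-methylpenta-1,3-dien-2-yl)oxy]silane | C=C(O[Si](C(C)C)(C(C)C)C(C)C)C=C(C)C
A2 | alternative 1 | 3-(prop-2-enoyl)-1,3-oxazolidin-2-one | C=CC(=O)N1CCOC1=O
A3 | alternative 1 | 3-{[2,2-dimethyl-4-(triisopropylsilyloxy)cyclohex-3-en-1-yl]carbonyl}oxazolidin-2-one | O=C(N1CCOC1=O)[C@@H]2CCC(O[Si](C(C)C)(C(C)C)C(C)C)=CC2(C)C
A4 | alternative 2 | 3-[(tert-butyldimethylsilyl)oxy]-5,5-dimethyl-2-(3-methylbut-2-en-1-yl)-2-(prop-2-yn-1-yl)cyclohex-3-en-1-one | C#CC[C@]1(CC=C(C)C)C(=O)CC(C)(C)C=C1O[Si](C)(C)C(C)(C)C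
A5 | alternative 2 | 8,8-dimethyl-5-(3-methylbut-2-en-1-yl)bicyclo[3.3.1]non-2-ene-6,9-dione | [C@H]12C=CC[C@](CC=C(C)C)(C(=O)CC1(C)C)C2=O
A6 | alternative 3 | 2-{[2,6-dimethoxy-1-(3-methylbut-2-en-1-yl)cyclohexa-2,5-dien-1-yl]methyl}-3,3-dimethyloxirane | COC1=CCC=C(OC)C1(CC=C(C)C)C[C@H]2OC2(C)C
A7 | alternative 3 | 7-hydroxy-4-methoxy-8,8-dimethyl-5-(3-methylbut-2-en-1-yl)bicyclo[3.3.1]non-3-en-9-one | [C@H]12CC=C(OC)[C@](CC=C(C)C)(C[C@@H](O)C1(C)C)C2=O
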